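The cyclohexane ring C1–C6 carries its substituents (side chain at C1, methyl at C4, oxygen at C5 and C6) in the pattern of a Diels–Alder adduct between a 1‑oxy‑2‑methylbutadiene (C2–C5) and a trans C6=C1 enone. One catalytic asymmetric [4+2] reaction therefore forms C1–C2 and C5–C6, closes the carbocycle and fixes C1, C5 and C6. The acetyl group is a masked C6 acyloxy group, and the C5 silyl ether later steers the C3–C4 epoxidation before becoming the ketone. The precursors are the (E)‑silyl dienol ether of tiglic aldehyde and an (E)‑bromodienone whose 1‑bromovinyl group is the handle for C8–C11.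

Key step: step 4

Remark: skeleton locants are used throughout (ring C1–C6; C1 carries C7(=C14H2)–C8–C9–C10–C11; methyls on C4 and C11; β is the ring face of the C1 side chain), and the catalyst antipodes in steps 4 and 7 are assigned from the usual binding models and would be confirmed by Mosher ester analysis.

Step 1
Reactants: 1 (E)-2-methylbut-2-enal
Product: 2 (E)-tert-butyl(dimethyl)[(2-methylbuta-1,3-dien-1-yl)oxy]silane
Conditions: TBSOTf, Et3N, Et2O, 0 °C to rt
Reagents that add atoms: tert-butyldimethylsilyl trifluoromethanesulfonate, CC(C)(C)[Si](C)(C)OS(=O)(=O)C(F)(F)F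
Why: O‑silylation of the s‑trans enal followed by γ‑deprotonation (silyl dienol ether formation by soft enolisation) should give the diene with oxygen trans to the vinyl group, the (E)‑isomer required for an endo‑cis cycloadduct.

Step 2
Reactants: 3 acrolein
Product: 5 2-bromoacrolein, via 2,3-dibromopropanal 4 (not isolated)
Conditions: Br2, CH2Cl2, −78 °C; then Et3N, −78 to 0 °C
Reagents that add atoms: bromine, BrBr
Why: Bromine addition to the C=C bond and E1cB loss of HBr from the α‑bromo aldehyde (bromination–dehydrobromination) is the standard entry to 2‑bromoacrolein, which is used cold and at once because it polymerises.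

Step 3
Reactants: 5 2-bromoacrolein; 6 1-(triphenylphosphoranylidene)propan-2-one
Product: 7 (E)-5-bromohexa-3,5-dien-2-one
Conditions: CH2Cl2, 0 °C to rt
Reagents that add atoms: none
Why: Wittig olefination with a stabilised acyl ylide reacts only at the aldehyde and should give the (E)‑enone.

Step 4
Reactants: 2 (E)-silyl dienol ether; 7 (E)-5-bromohexa-3,5-dien-2-one
Product: 8 endo cycloadduct (acetyl cyclohexene)
Conditions: (S)-o-tolyl-CBS oxazaborolidine/Tf2NH (20 mol %), CH2Cl2, −78 to −40 °C
Reagents that add atoms: none
Why: The cationic boron binds the acetyl oxygen of the s‑trans enone (lone pair on the vinyl side, α‑C–H···O contact), which lowers the LUMO of C6=C1; the CH2 terminus of the diene (largest HOMO coefficient) bonds first to the β‑carbon C1 in a concerted, asynchronous [4πs+2πs] cycloaddition and C5–C6 closes second. The closest known reaction type is the oxazaborolidinium‑catalysed Diels–Alder reaction of silyloxy dienes with acyclic enones and acrylates. The cyclohexene ring is closed intermolecularly by the cycloaddition itself, four ring atoms coming from the diene and two from the enone. C1/C6 trans follows from the (E)‑enone geometry, C5‑OSi cis to acetyl from the endo transition state with the (E)‑silyloxy group, and the absolute sense from the catalyst phenyl group that covers the C6 Re face so that the diene adds to the Si face. The step needs ortho regiochemistry, secured by the 1‑oxygen substituent and the coordinated carbonyl, and selection of C6=C1 over the terminal C7=C14 bond, which is favoured because reaction there would make the bromine‑bearing carbon quaternary and is farther from the activating group.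

Step 5
Reactants: 8 endo cycloadduct
Product: 10 epoxy acetate, via epoxy ketone 9 (not isolated)
Conditions: mCPBA (4 equiv), Na2HPO4, CH2Cl2, 0 °C, then rt to 35 °C
Reagents that add atoms: 3-chloroperoxybenzoic acid, O=C(OO)c1cccc(Cl)c1
Why: Prilezhaev epoxidation should occur on the face opposite the pseudoaxial C5 silyl ether (β face, syn to the C1 substituent), the electron‑poor vinyl bromide not competing; continued exposure to the peracid then effects Baeyer–Villiger oxidation in which secondary C6 migrates in preference to methyl with retention.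

Step 6
Reactants: 11 4-methylpent-3-en-1-ol
Product: 12 4-methylpent-3-enal
Conditions: Dess–Martin periodinane, NaHCO3, CH2Cl2, 0 °C; filtered solution used at once
Reagents that add atoms: none
Why: Buffered Dess–Martin oxidation gives the β,γ‑unsaturated aldehyde without the acid or base that would move the double bond into conjugation.

Step 7
Reactants: 10 epoxy acetate; 12 4-methylpent-3-enal
Product: 13 C8 allylic alcohol
Conditions: CrCl2 (4 equiv), chiral oxazoline–sulfonamide ligand (4.4 equiv), Et3N (4.4 equiv), THF, rt; then NiCl2 (5 mol %), 12 (2 equiv), rt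
Reagents that add atoms: none
Why: Nozaki–Hiyama–Kishi coupling, in which Ni(0) inserts into C7–Br and the derived alkenylchromium(III) species adds only to the aldehyde (acetate, epoxide and silyl ether are inert); the ligand antipode is chosen so that addition occurs on the Re face of 12, setting C8 as S by reagent control.

Step 8
Reactants: 13 C8 allylic alcohol
Product: 14 C6,C8 diol
Conditions: DIBAL-H (4 equiv), CH2Cl2, −78 °C; Rochelle salt work-up
Reagents that add atoms: none
Why: Reductive ester cleavage through aluminium alkoxides at low temperature removes the acetate without the basic methanolysis that could let the cis C5 silyl group migrate to O6, and leaves epoxide and alkenes untouched.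

Step 9
Reactants: 14 C6,C8 diol; 15 angelic acid
Product: 17 bis-angelate, via angeloyl mixed anhydride 16 (not isolated)
Conditions: 15, 2,4,6-trichlorobenzoyl chloride, Et3N, toluene, rt; then 14, 80 °C
Reagents that add atoms: 2,4,6-trichlorobenzoyl chloride, O=C(Cl)c1c(Cl)cc(Cl)cc1Cl (its atoms reach intermediate 16 only)
Why: Yamaguchi‑type mixed‑anhydride esterification without DMAP acylates both secondary alcohols thermally and, with no nucleophilic catalyst to add reversibly to the enoate, should keep the (Z)‑geometry of the angeloyl groups.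

Step 10
Reactants: 17 bis-angelate
Product: 18 bis-epoxide
Conditions: D-fructose-derived Shi ketone (30 mol %), Oxone, K2CO3, Bu4NHSO4, MeCN/DMM–aq. borate buffer (pH 10.5), 0 °C
Reagents that add atoms: Oxone (potassium peroxymonosulfate), [K+].[O-]S(=O)(=O)OO
Why: Shi epoxidation, in which the chiral dioxirane reacts fastest with the electron‑rich trisubstituted C10=C11 bond (angelate and allylic 1,1‑disubstituted alkenes are deactivated) and the spiro transition state of this ketone should deliver oxygen to the face giving 10R.

Step 11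
Reactants: 18 bis-epoxide
Product: 19 C5 alcohol
Conditions: TBAF, AcOH (1:1), THF, 0 °C to rt
Reagents that add atoms: none
Why: Fluoride desilylation buffered with acetic acid stays near neutral, so neither 1,2‑acyl migration from O6 to O5 nor epoxide opening should occur.

Step 12
Reactants: 19 C5 alcohol
Product: 20 CNP0247177.1
Conditions: Dess–Martin periodinane, NaHCO3, CH2Cl2, 0 °C to rt
Reagents that add atoms: none
Why: Buffered Dess–Martin oxidation of the secondary alcohol gives the α,β‑epoxy ketone without enolising C6, so the trans C1/C6 relationship from step 4 is kept.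

Compound list

1 | (E)-2-methylbut-2-enal | C/C=C(\C)C=O | starting material
2 | (E)-tert-butyl(dimethyl)[(2-methylbuta-1,3-dien-1-yl)oxy]silane | C=C/C(C)=C/O[Si](C)(C)C(C)(C)C | intermediate
3 | acrolein | C=CC=O | starting material
4 | 2,3-dibromopropanal (racemic) | O=CC(Br)CBr | intermediate (not isolated)
5 | 2-bromoacrolein | C=C(Br)C=O | intermediate
6 | 1-(triphenylphosphoranylidene)propan-2-one | CC(=O)C=P(c1ccccc1)(c1ccccc1)c1ccccc1 | starting material
7 | (E)-5-bromohexa-3,5-dien-2-one | CC(=O)/C=C/C(Br)=C | intermediate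
8 | 1-[(1R,2R,6S)-6-(1-bromoethenyl)-2-{[tert-butyl(dimethyl)silyl]oxy}-3-methylcyclohex-3-en-1-yl]ethan-1-one (C1 bromovinyl β; C5 OTBS and C6 acetyl α) | C=C(Br)[C@H]1CC=C(C)[C@H](O[Si](C)(C)C(C)(C)C)[C@@H]1C(C)=O | intermediate
9 | 1-[(1R,2R,3R,4S,6R)-4-(1-bromoethenyl)-2-{[tert-butyl(dimethyl)silyl]oxy}-1-methyl-7-oxabicyclo[4.1.0]heptan-3-yl]ethan-1-one (8 with a β C3–C4 epoxide) | C=C(Br)[C@H]1C[C@H]2O[C@@]2(C)[C@H](O[Si](C)(C)C(C)(C)C)[C@@H]1C(C)=O | intermediate (not isolated)
10 | (1R,2R,3R,4S,6R)-4-(1-bromoethenyl)-2-{[tert-butyl(dimethyl)silyl]oxy}-1-methyl-7-oxabicyclo[4.1.0]heptan-3-yl acetate (C6 OAc α) | C=C(Br)[C@H]1C[C@H]2O[C@@]2(C)[C@H](O[Si](C)(C)C(C)(C)C)[C@@H]1OC(C)=O | intermediate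
11 | 4-methylpent-3-en-1-ol | CC(C)=CCCO | starting material
12 | 4-methylpent-3-enal | CC(C)=CCC=O | intermediate
13 | (1R,2R,3R,4R,6R)-2-{[tert-butyl(dimethyl)silyl]oxy}-4-[(3S)-3-hydroxy-6-methylhepta-1,5-dien-2-yl]-1-methyl-7-oxabicyclo[4.1.0]heptan-3-yl acetate (skeleton 8S) | C=C([C@H](CC=C(C)C)O)[C@H]1C[C@H]2O[C@@]2(C)[C@H](O[Si](C)(C)C(C)(C)C)[C@@H]1OC(C)=O | intermediate
14 | (1R,2R,3R,4R,6R)-2-{[tert-butyl(dimethyl)silyl]oxy}-4-[(3S)-3-hydroxy-6-methylhepta-1,5-dien-2-yl]-1-methyl-7-oxabicyclo[4.1.0]heptan-3-ol | C=C([C@H](CC=C(C)C)O)[C@H]1C[C@H]2O[C@@]2(C)[C@H](O[Si](C)(C)C(C)(C)C)[C@@H]1O | intermediate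
15 | angelic acid, (Z)-2-methylbut-2-enoic acid | C/C=C(/C)C(=O)O | starting material
16 | (Z)-2-methylbut-2-enoic 2,4,6-trichlorobenzoic anhydride | C/C=C(/C)C(=O)OC(=O)c1c(Cl)cc(Cl)cc1Cl | intermediate (not isolated)
17 | 6,8-di-O-angeloyl derivative of 14 (skeleton 1R,3R,4R,5R,6R,8S; C5 OTBS α; C10=C11 alkene) | C=C([C@H](CC=C(C)C)OC(=O)/C(C)=C\C)[C@H]1C[C@H]2O[C@@]2(C)[C@H](O[Si](C)(C)C(C)(C)C)[C@@H]1OC(=O)/C(C)=C\C | intermediate
18 | 17 with a (10R)-10,11-epoxide (skeleton 1R,3R,4R,5R,6R,8S,10R) | C=C([C@H](C[C@H]1OC1(C)C)OC(=O)/C(C)=C\C)[C@H]1C[C@H]2O[C@@]2(C)[C@H](O[Si](C)(C)C(C)(C)C)[C@@H]1OC(=O)/C(C)=C\C | intermediate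
19 | C5 α-alcohol from 18 (skeleton 1R,3R,4S,5R,6R,8S,10R; the C4 descriptor changes by CIP priority only) | C=C([C@H](C[C@H]1OC1(C)C)OC(=O)/C(C)=C\C)[C@H]1C[C@H]2O[C@@]2(C)[C@H](O)[C@@H]1OC(=O)/C(C)=C\C | intermediate
20 | CNP0247177.1 (skeleton 1R,3R,4R,6R,8S,10R; C5 ketone, β C3–C4 epoxide, angelates on O6 and O8, 10,11-epoxide) | C=C([C@H](C[C@H]1OC1(C)C)OC(=O)/C(C)=C\C)[C@H]1C[C@H]2O[C@@]2(C)C(=O)[C@@H]1OC(=O)/C(C)=C\C | target

Total step count: 12. Longest linear sequence: 10 steps (acrolein 3 through steps 2, 3, 4, 5, 7, 8, 9, 10, 11, 12).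

Steps most likely to fail

1. Step 4. A methyl ketone offers the catalyst two lone pairs and binds more weakly than an enal, so facial discrimination may be poor. The diene may also add to the terminal bromoalkene, or transfer its silyl group in a Mukaiyama–Michael pathway. If only the absolute sense proves opposite, the D‑proline‑derived catalyst is used without other change. The fallback sets out from 5: Wittig reaction with (triphenylphosphoranylidene)acetaldehyde should give (E)-4-bromopenta-2,4-dienal F1. Its cycloaddition with 2 under the antipodal oxazaborolidinium catalyst (enals bind through a single formyl C–H···O mode that exposes the opposite α‑face and are more reactive) should give the aldehyde cycloadduct F2. Addition of MeMgBr at −78 °C gives the methyl carbinol F3, and Dess–Martin oxidation returns to the route at 8.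

2. Step 7. Ligand control may be overridden by the two stereogenic partners, giving poor facial selectivity at the aldehyde and a C8 epimer mixture. The fallback sets out from 10: the Ni/Cr coupling with 12 is run without chiral ligand (CrCl2, NiCl2 cat., DMSO) to give the C8-epimeric alcohol mixture F4. Dess–Martin oxidation gives the C8 enone F5, and reduction with (R)‑Me‑CBS/catecholborane in toluene at −78 °C (the branched alkenyl group acting as the large substituent) should give the 8S alcohol, returning to the route at 13.

3. Step 9. Acyl transfer to the hindered C6 hydroxyl may stall, and prolonged heating may isomerise the angeloyl group to the tigloyl group. The fallback sets out from 14: EDC/DMAP esterification with 2‑[bis(2,2,2‑trifluoroethoxy)phosphoryl]propanoic acid gives the bis(phosphonopropionate) F6. A double Still–Gennari olefination with acetaldehyde (KHMDS, 18‑crown‑6, THF, −78 °C) then builds both (Z)‑2‑methylbut‑2‑enoates on the molecule, returning to the route at 17.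

Further compounds

F1 | step 4 | (E)-4-bromopenta-2,4-dienal | O=C/C=C/C(Br)=C
F2 | step 4 | (1R,2R,6S)-6-(1-bromoethenyl)-2-{[tert-butyl(dimethyl)silyl]oxy}-3-methylcyclohex-3-ene-1-carbaldehyde | C=C(Br)[C@H]1CC=C(C)[C@H](O[Si](C)(C)C(C)(C)C)[C@@H]1C=O
F3 | step 4 | 1-[6-(1-bromoethenyl)-2-{[tert-butyl(dimethyl)silyl]oxy}-3-methylcyclohex-3-en-1-yl]ethan-1-ol, ring configuration as in 8, carbinol epimers | C=C(Br)[C@H]1CC=C(C)[C@H](O[Si](C)(C)C(C)(C)C)[C@@H]1C(C)O
F4 | step 7 | C8-epimer mixture of alcohol 13 | C=C(C(O)CC=C(C)C)[C@H]1C[C@H]2O[C@@]2(C)[C@H](O[Si](C)(C)C(C)(C)C)[C@@H]1OC(C)=O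
F5 | step 7 | C8 enone corresponding to 13 | C=C(C(=O)CC=C(C)C)[C@H]1C[C@H]2O[C@@]2(C)[C@H](O[Si](C)(C)C(C)(C)C)[C@@H]1OC(C)=O
F6 | step 9 | 6,8-bis-O-{2-[bis(2,2,2-trifluoroethoxy)phosphoryl]propanoyl} derivative of 14 (epimers at the phosphonate α-carbons) | C=C([C@H](CC=C(C)C)OC(=O)C(C)P(=O)(OCC(F)(F)F)OCC(F)(F)F)[C@H]1C[C@H]2O[C@@]2(C)[C@H](O[Si](C)(C)C(C)(C)C)[C@@H]1OC(=O)C(C)P(=O)(OCC(F)(F)F)OCC(F)(F)F
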